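The numbers were chosen freely; the result is computed.

The question before the meeting was how much of the electrophile has reacted in this flask by the end of the run, and how much of the unused nucleophile is still free then.

electrophile 0.20 M; nucleophile 0.260 M; free base 0.160 M; protic impurity 0.0200 M; time 2.5 min

    protic impurity + free base → quenched reagent (k1 = 4.7 M⁻¹ s⁻¹)
    nucleophile + acid set free ⇌ protonated nucleophile, settled at all times (K2 = 37000 M⁻¹)
    electrophile + nucleophile → acid set free + product (k3 = 0.25 M⁻¹ s⁻¹)
    electrophile + acid set free ⇌ idle adduct, settled at all times (K4 = 15 M⁻¹)
    acid set free + free base ⇌ salt of the base, settled at all times (K5 = 6.6 M⁻¹)

* part of the electrophile that has reacted at 2.5 min
* share of the unused nucleophile that is free and not bound as protonated nucleophile, at 2.5 min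

- amounts and yields of acid set free count idle adduct too
- run time (flask): 2.5 min

I opened by putting the takers of the acid set free on a logarithmic scale. Equilibrium constant times starting concentration is 9600 for the nucleophile, which stands 3.51 powers of ten above the stronger of the other two. I therefore held that, as long as the nucleophile outbids the other takers so, each turnover costs two nucleophiles. I proposed the break point, the fraction of the charged electrophile reacted when two nucleophiles per turnover have taken up the whole nucleophile charge, 65.0%, which makes the nucleophile the limiting reagent.

I added that the half-life of the electrophile by the coupling step alone, the other concentrations as charged, 0.18 min, is shorter than the run by 1.15 powers of ten, so the flask should reach the break point in time. My answer for the reacted part was therefore 65.0%.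

My reckoning went no further: for the free share I committed to no number.

The maker of the forecast then tabled 65.8% reacted and a free share of 1.5%, on the ground “so each turnover uses two nucleophiles”. That reacted part lies 0.8 percentage points above my break point.

The flask gives 66.7% reacted and a free share of 1.51%, so both forecast numbers stand within their margins. Free nucleophile is then 0.746% of its charge, less than the 33% of the charged electrophile still unbound, and the reacted part stands 1.7 points past the break point. The forecast's reacted part does not carry over to a changed charge: the neighbour flask with 0.34 M of electrophile, other charges and time held, has its break point at 38.2%. That flask reaches 43.9% reacted, with 40.7% of its electrophile as product.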